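## Retrosynthetic overview

1. Target ⇒ macrocyclic C8 silyl ether / C10 tertiary ketol by removing the ester endgame (methacrylate at C8, acetate at C10); the C13 acetate is carried from the start.
2. Ten-membered carbocycle ⇒ seco keto-aldehyde by cutting C1–C10 (NHC-catalysed aldehyde–ketone benzoin macrocyclisation, sets C10); this ring is formed last.
3. Butenolide and C5–C6 bond ⇒ (Z)-alkenyl iodide + (Z)-formyl acrylate (asymmetric Nozaki–Hiyama–Kishi addition, then lactonisation, sets C6); the butenolide is formed second.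
4. (Z)-Formyl acrylate ⇒ 3,4-disubstituted furan (singlet-oxygen unmasking); its β-silyloxy ketone arm ⇒ furan aldehyde + acetone (prolinamide-catalysed aldol, sets C8, the first stereocentre).
5. Ring order: furan (bought, a masked butenolide) → butenolide (step 7) → ten-membered ring (step 9).

Numbering used in the text (germacrane): C1 = ring ketone, C4=C5 = ring olefin, C6 = lactone CH–O, C7=C11 = butenolide olefin, C8 = methacryloyloxy carbon, C10 = acetoxy carbon, C12 = lactone carbonyl, C13 = acetoxymethyl carbon.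

Assumption: the ligand antipode in step 7 and the triazolium antipode in step 9 are the ones that give the drawn 6R and 10S centres; the triazolium antipode named is that expected from the usual facial models, and both choices would be confirmed in the first run.

## Route

Step 1
Reactants: 1 furan-3,4-diyldimethanol
Product: 2 4-(hydroxymethyl)furan-3-carbaldehyde
Conditions: MnO2 (8 equiv), CH2Cl2, rt, stopped at ca. 85% conversion
Reagents that add atoms: none
Why: Activated MnO2 oxidises heteroaryl carbinols (benzylic-type oxidation), and the first formyl group deactivates the ring toward a second oxidation while the strained 3,4-fused lactol does not form, so the mono-aldehyde is isolated.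

Step 2
Reactants: 2 4-(hydroxymethyl)furan-3-carbaldehyde
Product: 3 (4-formylfuran-3-yl)methyl acetate
Conditions: Ac2O, pyridine, DMAP (cat.), CH2Cl2, 0 °C
Reagents that add atoms: acetic anhydride CC(=O)OC(C)=O
Why: DMAP-catalysed acylation of the primary alcohol (nucleophilic acyl substitution) installs at the outset the acetate that becomes the C13 acetoxymethyl group.

Step 3
Reactants: 3 (4-formylfuran-3-yl)methyl acetate; 4 acetone
Product: 5 [4-[(1S)-1-hydroxy-3-oxobutyl]furan-3-yl]methyl acetate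
Conditions: (2R)-N-[(2R)-1-hydroxy-4-methyl-1,1-diphenylpentan-2-yl]pyrrolidine-2-carboxamide (10 mol %), acetone (solvent), −35 °C
Reagents that add atoms: none
Why: Enamine-catalysed direct asymmetric aldol reaction (List–Barbas–Singh type): the D-series prolinamide forms the acetone enamine and its amide N–H and carbinol O–H hydrogen-bond the aldehyde so that the Si face is attacked, setting C8 as S (≥95% ee expected).

Step 4
Reactants: 5 [4-[(1S)-1-hydroxy-3-oxobutyl]furan-3-yl]methyl acetate
Product: 6 [4-[(1S)-1-[tert-butyl(dimethyl)silyl]oxy-3-oxobutyl]furan-3-yl]methyl acetate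
Conditions: TBSOTf, 2,6-lutidine, CH2Cl2, −78 °C
Reagents that add atoms: tert-butyldimethylsilyl trifluoromethanesulfonate CC(C)(C)[Si](C)(C)OS(=O)(=O)C(F)(F)F
Why: Silyl triflate silylation with a hindered pyridine base protects the C8 hydroxyl without touching the methyl ketone, blocking retro-aldol, acetyl migration and later lactonisation onto C12.

Step 5
Reactants: 6 [4-[(1S)-1-[tert-butyl(dimethyl)silyl]oxy-3-oxobutyl]furan-3-yl]methyl acetate
Product: 9 methyl (2Z,4S)-2-(acetyloxymethyl)-4-[tert-butyl(dimethyl)silyl]oxy-3-formyl-6-oxohept-2-enoate, via furan endoperoxide 7 (not isolated), via pseudo-acid 8 (not isolated)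
Conditions: O2, hν (visible), tetraphenylporphyrin (1 mol %), iPr2NEt (3 equiv), CH2Cl2, −78 °C; then MeI, DMF, −78 °C to rt
Reagents that add atoms: dioxygen (used as singlet oxygen) O=O; iodomethane CI
Why: [4+2] cycloaddition of singlet oxygen gives endoperoxide 7, the hindered amine removes the less encumbered bridgehead hydrogen next to the acetoxymethyl arm (Kornblum–DeLaMare fragmentation, Faulkner regiocontrol) so that this carbon becomes C12, and the ammonium carboxylate of ring-opened 8 is O-methylated in the same pot to the (Z)-formyl ester.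

Step 6
Reactants: 10 pent-4-yn-1-ol
Product: 13 (4Z)-5-iodo-4-methylpent-4-en-1-ol, via E-alkenylalane 11 (not isolated), via cyclic Z-alkenylalane 12 (not isolated)
Conditions: Me3Al (3 equiv), Cp2ZrCl2 (25 mol %), ClCH2CH2Cl, rt; then reflux, 72 h; then iodine, THF, −30 to 0 °C
Reagents that add atoms: trimethylaluminium C[Al](C)C; iodine [I][I]
Why: Negishi zirconium-catalysed syn-carboalumination followed by alkoxide-chelation-driven isomerisation of the alkenylalane gives net anti-addition of methyl and aluminium, and iodinolysis with retention delivers the (Z)-iodide in which the chain and iodine are cis.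

Step 7
Reactants: 9 methyl (2Z,4S)-2-(acetyloxymethyl)-4-[tert-butyl(dimethyl)silyl]oxy-3-formyl-6-oxohept-2-enoate; 13 (4Z)-5-iodo-4-methylpent-4-en-1-ol
Product: 15 [(5R)-4-[(1S)-1-[tert-butyl(dimethyl)silyl]oxy-3-oxobutyl]-5-[(1Z)-5-hydroxy-2-methylpent-1-en-1-yl]-2-oxo-2,5-dihydrofuran-3-yl]methyl acetate, via open-chain hydroxy ester 14 (not isolated)
Conditions: 13 (1.5 equiv), CrCl2 (10 mol %), chiral N-[2-(4-isopropyl-4,5-dihydro-1,3-oxazol-2-yl)-6-methoxyphenyl]methanesulfonamide (11 mol %, the enantiomer that gives 15), 1,8-bis(dimethylamino)naphthalene (11 mol %), NiCl2(2,9-dimethyl-1,10-phenanthroline) (2 mol %), Mn (2 equiv), Cp2ZrCl2 (2.5 equiv), LiCl (2 equiv), MeCN, rt; then PPTS (cat.), CH2Cl2, rt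
Reagents that add atoms: none
Why: Catalytic asymmetric Nozaki–Hiyama–Kishi coupling: nickel activation of the alkenyl iodide and transmetalation give an alkenylchromium species that adds only to the aldehyde (ketone, esters and free hydroxyl tolerated) with retention of the Z geometry, the oxazoline–sulfonamide ligand on chromium selects the aldehyde face to set C6 as R, and the (E)-γ-alkoxy ester 14 lactonises to the butenolide.

Step 8
Reactants: 15 [(5R)-4-[(1S)-1-[tert-butyl(dimethyl)silyl]oxy-3-oxobutyl]-5-[(1Z)-5-hydroxy-2-methylpent-1-en-1-yl]-2-oxo-2,5-dihydrofuran-3-yl]methyl acetate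
Product: 16 [(5R)-4-[(1S)-1-[tert-butyl(dimethyl)silyl]oxy-3-oxobutyl]-5-[(1Z)-2-methyl-5-oxopent-1-en-1-yl]-2-oxo-2,5-dihydrofuran-3-yl]methyl acetate
Conditions: Dess–Martin periodinane, NaHCO3, CH2Cl2, 0 °C
Reagents that add atoms: none
Why: Dess–Martin oxidation converts the only free (primary) alcohol into the aldehyde under buffered, non-basic conditions that leave the epimerisable C6 and the β-silyloxy ketone untouched.

Step 9
Reactants: 16 [(5R)-4-[(1S)-1-[tert-butyl(dimethyl)silyl]oxy-3-oxobutyl]-5-[(1Z)-2-methyl-5-oxopent-1-en-1-yl]-2-oxo-2,5-dihydrofuran-3-yl]methyl acetate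
Product: 17 [(4S,6S,10Z,11aR)-4-[tert-butyl(dimethyl)silyl]oxy-6-hydroxy-6,10-dimethyl-2,7-dioxo-2,4,5,6,7,8,9,11a-octahydrocyclodeca[b]furan-3-yl]methyl acetate
Conditions: (5aS,10bR)-2-(pentafluorophenyl)-5a,10b-dihydro-4H,6H-indeno[2,1-b][1,2,4]triazolo[4,3-d][1,4]oxazin-2-ium tetrafluoroborate (20 mol %), iPr2NEt (20 mol %), toluene, 1 mM (16 added over 12 h), 40 °C
Reagents that add atoms: none
Why: Proposed new method: an NHC-catalysed macrocyclising aldehyde–ketone crossed benzoin, in which the triazolylidene adds to the unhindered C1 aldehyde to give the Breslow intermediate (acyl anion equivalent) that attacks the C10 methyl ketone intramolecularly; the (Z)-olefin and the planar butenolide hold the two termini in a cisoid arc, intermolecular aldehyde–aldehyde benzoin adducts form reversibly and funnel back while the tertiary α-ketol is the sink, and the chiral aminoindanol-derived carbene (reinforced by the β-silyloxy centre) selects the ketone face to set C10 as S; the closest known reaction is the NHC-catalysed intramolecular aldehyde–ketone crossed benzoin cyclisation to five- and six-membered tertiary α-ketols, which has not been shown for a medium ring.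

Step 10
Reactants: 17 [(4S,6S,10Z,11aR)-4-[tert-butyl(dimethyl)silyl]oxy-6-hydroxy-6,10-dimethyl-2,7-dioxo-2,4,5,6,7,8,9,11a-octahydrocyclodeca[b]furan-3-yl]methyl acetate
Product: 18 [(4S,6S,10Z,11aR)-4,6-dihydroxy-6,10-dimethyl-2,7-dioxo-2,4,5,6,7,8,9,11a-octahydrocyclodeca[b]furan-3-yl]methyl acetate
Conditions: HF·pyridine, pyridine, THF, 0 °C to rt
Reagents that add atoms: none
Why: Fluoride-mediated Si–O cleavage under buffered acidic conditions removes the TBS ether without base, which could epimerise C6 or move the lactone to the C8 oxygen.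

Step 11
Reactants: 18 [(4S,6S,10Z,11aR)-4,6-dihydroxy-6,10-dimethyl-2,7-dioxo-2,4,5,6,7,8,9,11a-octahydrocyclodeca[b]furan-3-yl]methyl acetate
Product: 19 [(4S,6S,10Z,11aR)-3-(acetyloxymethyl)-6-hydroxy-6,10-dimethyl-2,7-dioxo-2,4,5,6,7,8,9,11a-octahydrocyclodeca[b]furan-4-yl] 2-methylprop-2-enoate
Conditions: methacrylic anhydride (1.5 equiv), DMAP (10 mol %), pyridine, CH2Cl2, 0 °C
Reagents that add atoms: methacrylic anhydride C=C(C)C(=O)OC(=O)C(C)=C
Why: DMAP-catalysed acylation discriminates sterically between the secondary C8 hydroxyl and the tertiary α-ketol hydroxyl, so only the C8 methacrylate forms.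

Step 12
Reactants: 19 [(4S,6S,10Z,11aR)-3-(acetyloxymethyl)-6-hydroxy-6,10-dimethyl-2,7-dioxo-2,4,5,6,7,8,9,11a-octahydrocyclodeca[b]furan-4-yl] 2-methylprop-2-enoate
Product: 20 [(4S,6S,10Z,11aR)-6-acetyloxy-3-(acetyloxymethyl)-6,10-dimethyl-2,7-dioxo-2,4,5,6,7,8,9,11a-octahydrocyclodeca[b]furan-4-yl] 2-methylprop-2-enoate (CNP0115165.3)
Conditions: Ac2O, Sc(OTf)3 (5 mol %), MeCN, −20 °C
Reagents that add atoms: acetic anhydride CC(=O)OC(C)=O
Why: Sc(OTf)3-catalysed acylation with Ac2O acetylates hindered tertiary alcohols at low temperature under non-basic conditions, completing the target without disturbing C6 or the methacrylate.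

## Compound list

1 | furan-3,4-diyldimethanol | OCc1cocc1CO | starting material
2 | 4-(hydroxymethyl)furan-3-carbaldehyde | O=Cc1cocc1CO | intermediate
3 | (4-formylfuran-3-yl)methyl acetate | CC(=O)OCc1cocc1C=O | intermediate
4 | acetone | CC(C)=O | starting material
5 | [4-[(1S)-1-hydroxy-3-oxobutyl]furan-3-yl]methyl acetate | CC(=O)C[C@H](O)c1cocc1COC(C)=O | intermediate
6 | [4-[(1S)-1-[tert-butyl(dimethyl)silyl]oxy-3-oxobutyl]furan-3-yl]methyl acetate | CC(=O)C[C@H](O[Si](C)(C)C(C)(C)C)c1cocc1COC(C)=O | intermediate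
7 | [6-[(1S)-1-[tert-butyl(dimethyl)silyl]oxy-3-oxobutyl]-2,3,7-trioxabicyclo[2.2.1]hept-5-en-5-yl]methyl acetate (furan endoperoxide, bridgehead epimers) | CC(=O)C[C@H](O[Si](C)(C)C(C)(C)C)C1=C(COC(C)=O)C2OOC1O2 | intermediate
8 | [4-[(1S)-1-[tert-butyl(dimethyl)silyl]oxy-3-oxobutyl]-5-hydroxy-2-oxo-2,5-dihydrofuran-3-yl]methyl acetate (pseudo-acid, C5 anomers) | CC(=O)C[C@H](O[Si](C)(C)C(C)(C)C)C1=C(COC(C)=O)C(=O)OC1O | intermediate
9 | methyl (2Z,4S)-2-(acetyloxymethyl)-4-[tert-butyl(dimethyl)silyl]oxy-3-formyl-6-oxohept-2-enoate | CC(=O)C[C@H](O[Si](C)(C)C(C)(C)C)/C(C=O)=C(\COC(C)=O)C(=O)OC | intermediate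
10 | pent-4-yn-1-ol | C#CCCCO | starting material
11 | dimethylaluminium (4E)-5-(dimethylalumanyl)-4-methylpent-4-en-1-olate (E-alkenylalane) | C[Al](C)OCCC/C(C)=C/[Al](C)C | intermediate
12 | 2,4-dimethyl-1-oxa-2-aluminacyclohept-3-ene (cyclic Z-alkenylalane alkoxide) | C[Al]1OCCCC(C)=C1 | intermediate
13 | (4Z)-5-iodo-4-methylpent-4-en-1-ol | OCCC/C(C)=C\I | intermediate
14 | methyl (2E,4R,5Z)-2-(acetyloxymethyl)-3-[(1S)-1-[tert-butyl(dimethyl)silyl]oxy-3-oxobutyl]-4,9-dihydroxy-6-methylnona-2,5-dienoate | OCCC/C(C)=C\[C@@H](O)/C(=C(/COC(C)=O)C(=O)OC)[C@@H](O[Si](C)(C)C(C)(C)C)CC(C)=O | intermediate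
15 | [(5R)-4-[(1S)-1-[tert-butyl(dimethyl)silyl]oxy-3-oxobutyl]-5-[(1Z)-5-hydroxy-2-methylpent-1-en-1-yl]-2-oxo-2,5-dihydrofuran-3-yl]methyl acetate | OCCC/C(C)=C\[C@H]1OC(=O)C(COC(C)=O)=C1[C@@H](O[Si](C)(C)C(C)(C)C)CC(C)=O | intermediate
16 | [(5R)-4-[(1S)-1-[tert-butyl(dimethyl)silyl]oxy-3-oxobutyl]-5-[(1Z)-2-methyl-5-oxopent-1-en-1-yl]-2-oxo-2,5-dihydrofuran-3-yl]methyl acetate | O=CCC/C(C)=C\[C@H]1OC(=O)C(COC(C)=O)=C1[C@@H](O[Si](C)(C)C(C)(C)C)CC(C)=O | intermediate
17 | [(4S,6S,10Z,11aR)-4-[tert-butyl(dimethyl)silyl]oxy-6-hydroxy-6,10-dimethyl-2,7-dioxo-2,4,5,6,7,8,9,11a-octahydrocyclodeca[b]furan-3-yl]methyl acetate | CC(C)(C)[Si](C)(C)O[C@H]1C[C@](C)(O)C(=O)CC/C(C)=C\[C@H]2OC(=O)C(COC(C)=O)=C12 | intermediate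
18 | [(4S,6S,10Z,11aR)-4,6-dihydroxy-6,10-dimethyl-2,7-dioxo-2,4,5,6,7,8,9,11a-octahydrocyclodeca[b]furan-3-yl]methyl acetate | O[C@H]1C[C@](C)(O)C(=O)CC/C(C)=C\[C@H]2OC(=O)C(COC(C)=O)=C12 | intermediate
19 | [(4S,6S,10Z,11aR)-3-(acetyloxymethyl)-6-hydroxy-6,10-dimethyl-2,7-dioxo-2,4,5,6,7,8,9,11a-octahydrocyclodeca[b]furan-4-yl] 2-methylprop-2-enoate | C=C(C)C(=O)O[C@H]1C[C@](C)(O)C(=O)CC/C(C)=C\[C@H]2OC(=O)C(COC(C)=O)=C12 | intermediate
20 | [(4S,6S,10Z,11aR)-6-acetyloxy-3-(acetyloxymethyl)-6,10-dimethyl-2,7-dioxo-2,4,5,6,7,8,9,11a-octahydrocyclodeca[b]furan-4-yl] 2-methylprop-2-enoate | C=C(C)C(=O)O[C@H]1C[C@](C)(OC(C)=O)C(=O)CC/C(C)=C\[C@H]2OC(=O)C(COC(C)=O)=C12 | target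

## Step count and risks

Total steps: 12. Longest linear sequence: 11 steps (1 → 2 → 3 → 5 → 6 → 9 → 15 → 16 → 17 → 18 → 19 → 20); the alkenyl iodide 13 is made in one step off the main line.

The three steps most likely to fail:

Step 9, the proposed new benzoin macrocyclisation. It may stall at oligomeric acyloins, lose silanol from the β-silyloxy ketone by elimination, or epimerise C6 through the butenolide dienolate under the carbene/amine. The fallback uses known chemistry, sets out from 16 and returns at 17. Treat 16 with SmI2 (3 equiv, THF, −78 °C, 1 mM, no HMPA) so that the aldehyde-derived ketyl couples with the methyl ketone in a chelated intramolecular pinacol reaction. This gives the macrocyclic 1,2-diol [(4S,6S,10Z,11aR)-4-[tert-butyl(dimethyl)silyl]oxy-6,7-dihydroxy-6,10-dimethyl-2-oxo-2,4,5,6,7,8,9,11a-octahydrocyclodeca[b]furan-3-yl]methyl acetate F1, whose new secondary carbinol configuration is irrelevant. IBX (DMSO, rt) then oxidises only the secondary carbinol and rejoins the route at 17.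

Step 7, the asymmetric alkenyl addition. The electron-poor (Z)-formyl acrylate may be reduced by low-valent chromium, and the ligand may give poor facial control next to the tetrasubstituted olefin. The fallback sets out from 9 and 13 and returns at 15; it replaces catalyst control by a stereorandom coupling with diastereomer separation and recycling. Run the coupling without ligand (CrCl2 3 equiv, NiCl2 1 mol %, DMSO–THF, rt) to obtain 15 together with its C6 epimer [(5S)-4-[(1S)-1-[tert-butyl(dimethyl)silyl]oxy-3-oxobutyl]-5-[(1Z)-5-hydroxy-2-methylpent-1-en-1-yl]-2-oxo-2,5-dihydrofuran-3-yl]methyl acetate F2. The two are diastereomers (C8 is fixed) and are separated on silica. F2 is re-equilibrated by reversible γ-deprotonation (DBU 5 mol %, CH2Cl2, −20 °C) to a 15/F2 mixture and separated again.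

Step 5, the regiochemistry of the endoperoxide fragmentation. Both bridgehead hydrogens carry a neighbouring substituent, so the wrong carbon may become the carboxyl carbon. The fallback sets out from 6 and returns at 8; it replaces base-controlled by silyl-directed regiochemistry. Ir-catalysed C–H silylation ([Ir(OMe)(cod)]2, 4,4′-di-tert-butyl-2,2′-bipyridine, Et3SiH, norbornene, THF, 80 °C) takes the less hindered α-C–H next to the acetoxymethyl arm and gives [4-[(1S)-1-[tert-butyl(dimethyl)silyl]oxy-3-oxobutyl]-2-(triethylsilyl)furan-3-yl]methyl acetate F3. Photooxygenation of F3 without amine (O2, hν, tetraphenylporphyrin, CH2Cl2, −78 °C) proceeds by 1,2-silyl shift to the peroxide oxygen (Katsumura oxidation), so the silylated carbon becomes C12 whatever the sterics. This gives triethylsilyl (2Z,4S)-2-(acetyloxymethyl)-4-[tert-butyl(dimethyl)silyl]oxy-3-formyl-6-oxohept-2-enoate F4, which is hydrolysed on aqueous work-up to pseudo-acid 8 and methylated (MeI, iPr2NEt, DMF) to 9 as in step 5.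

Further compounds
F1 | step 9 | [(4S,6S,10Z,11aR)-4-[tert-butyl(dimethyl)silyl]oxy-6,7-dihydroxy-6,10-dimethyl-2-oxo-2,4,5,6,7,8,9,11a-octahydrocyclodeca[b]furan-3-yl]methyl acetate | CC(C)(C)[Si](C)(C)O[C@H]1C[C@](C)(O)C(O)CC/C(C)=C\[C@H]2OC(=O)C(COC(C)=O)=C12
F2 | step 7 | [(5S)-4-[(1S)-1-[tert-butyl(dimethyl)silyl]oxy-3-oxobutyl]-5-[(1Z)-5-hydroxy-2-methylpent-1-en-1-yl]-2-oxo-2,5-dihydrofuran-3-yl]methyl acetate | OCCC/C(C)=C\[C@@H]1OC(=O)C(COC(C)=O)=C1[C@@H](O[Si](C)(C)C(C)(C)C)CC(C)=O
F3 | step 5 | [4-[(1S)-1-[tert-butyl(dimethyl)silyl]oxy-3-oxobutyl]-2-(triethylsilyl)furan-3-yl]methyl acetate | CC(=O)C[C@H](O[Si](C)(C)C(C)(C)C)c1coc([Si](CC)(CC)CC)c1COC(C)=O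
F4 | step 5 | triethylsilyl (2Z,4S)-2-(acetyloxymethyl)-4-[tert-butyl(dimethyl)silyl]oxy-3-formyl-6-oxohept-2-enoate | CC(=O)C[C@H](O[Si](C)(C)C(C)(C)C)/C(C=O)=C(\COC(C)=O)C(=O)O[Si](CC)(CC)CC
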